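**Retrosynthetic overview**
- The route rests on two features of the skeleton. In ring A the acetoxy carbon C2 is joined to the ring-fusion carbon C10 through the single methylene C1, so a C2 aldehyde and a C10=C1 methylene on ring B form an ene pair. In ring B, C7, C8 and C11 trace the gem-dimethylcyclopropane of (+)-3-carene with the correct absolute sense at C7.
- Target ⇒ 8α,9α-diol 23 + angelic acid (C9–O acylation last); the isopropenyl group comes from a C11 carbinol and the cis-diol from OsO4 on a C8=C9 alkene.
- The C8=C9 alkene and C11–OH come from cyclopropylcarbinyl-to-homoallyl opening (C8–C11 bond) of the 9α-carbinol 18, itself made by hydroboration of the C9=C10 alkene of 15.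
- Ring A of 15 comes from C1–C2 bond formation in a type 2 carbonyl-ene cyclisation of aldehyde 13; 13 comes from isocaranone by a ketal Claisen rearrangement with (E)-crotyl alcohol (C4–C5 bond), methylenation and chain-end oxidation.
- Ring order: ring B and the three-membered ring are taken from (+)-3-carene; ring A is closed in step 8; the three-membered ring is opened in step 11.

Key step: step 8

Remark: eremophilane numbering is used throughout (ring A = C1–C5, C10; ring B = C5–C10; C11 = future isopropenyl carbon; C14 = methyl on C5; C15 = methyl on C4), β is the face of the C11 bridge and of C14, and commercial (+)-3-carene is taken as the (1S,6R) enantiomer.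

**Step 1**
Reactants: 1 (+)-3-carene
Product: 3 (−)-4-isocaranol, via bis(4-isocaranyl)borane 2 (not isolated)
Conditions: BH3·SMe2 (0.55 equiv), THF, 0 °C → rt; then NaOH, H2O2, 0 °C → rt
Reagents that add atoms: borane–dimethyl sulfide, C[S+](C)[BH3-] (boron of 2); hydrogen peroxide, OO (oxygen of 3)
Why: Brown hydroboration–oxidation, in which B–H adds syn to the trisubstituted alkene from the face away from the gem-dimethylcyclopropane with boron on the less substituted carbon (C10), and C–B oxidation with retention gives the alcohol trans to the bridge.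

**Step 2**
Reactants: 3 (−)-4-isocaranol
Product: 4 isocaran-4-one
Conditions: (n-Pr4N)RuO4 (5 mol%), NMO, 4 Å MS, CH2Cl2, rt
Reagents that add atoms: none
Why: Ley–Griffith oxidation of a secondary alcohol to the ketone under neutral conditions that leave the cyclopropane untouched.

**Step 3**
Reactants: 4 isocaran-4-one
Product: 5 isocaran-4-one dimethyl ketal
Conditions: HC(OMe)3, MeOH, p-TsOH·H2O (cat.), rt; Et3N quench
Reagents that add atoms: trimethyl orthoformate, COC(OC)OC; methanol, CO
Why: Acid-catalysed ketalisation driven by the orthoformate as water scavenger at room temperature, where the cyclopropane should be stable; the configuration at C5 is of no consequence because step 4 erases it.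

**Step 4**
Reactants: 5 isocaran-4-one dimethyl ketal; 6 (E)-crotyl alcohol
Product: 9 Claisen ketone (C10 ketone with quaternary C5 carrying C14 on the β face and the (S)-but-3-en-2-yl chain on the α face), via mixed methyl crotyl ketal 7 (not isolated), via crotyl enol ether 8 (not isolated)
Conditions: 6 (3 equiv), EtCO2H (10 mol%), xylene, 130 °C, MeOH distilled off
Reagents that add atoms: none
Why: Ketal Claisen rearrangement, in which acid-catalysed exchange and loss of methanol give the allyl enol ethers reversibly and the tetrasubstituted C5=C10 isomer rearranges [3,3] through a chair on the face opposite the cyclopropane bridge, setting quaternary C5 (C14 cis to the bridge), while the equatorial methyl of the (E)-crotyl unit in that chair sets C4 so that C15 will be cis to C14; a C9-crotylated regioisomer, if formed, should be separable.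

**Step 5**
Reactants: 9 Claisen ketone
Product: 10 methylidene diene (C10=C1 exocyclic methylene, C4 vinyl)
Conditions: Ph3PCH3Br, KOt-Bu, toluene, 90 °C
Reagents that add atoms: methyltriphenylphosphonium bromide, C[P+](c1ccccc1)(c1ccccc1)c1ccccc1.[Br-]
Why: Wittig methylenation under forcing conditions suited to a hindered ketone whose α-quaternary C5 cannot epimerise, enolisation toward C9 merely returning the ketone.

**Step 6**
Reactants: 10 methylidene diene
Product: 12 primary alcohol (C2 carbinol), via alkylbis(siamyl)borane 11 (not isolated)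
Conditions: Sia2BH (1.3 equiv, from BH3·SMe2 and 2-methylbut-2-ene), THF, 0 °C; then NaOH, H2O2, 0 °C → rt
Reagents that add atoms: disiamylborane, CC(C)C(C)BC(C)C(C)C (boron of 11); hydrogen peroxide, OO (oxygen of 12)
Why: Brown hydroboration with a bulky dialkylborane, which should add anti-Markovnikov to the monosubstituted vinyl group far faster than to the 1,1-disubstituted methylene flanked by quaternary C5.

**Step 7**
Reactants: 12 primary alcohol
Product: 13 carane aldehyde (C2 aldehyde, C10=C1 methylene)
Conditions: (n-Pr4N)RuO4 (5 mol%), NMO, 4 Å MS, CH2Cl2, rt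
Reagents that add atoms: none
Why: Ley–Griffith oxidation stops at the aldehyde and is neutral, so no premature acid-induced cyclisation onto the methylene is expected.

**Step 8**
Reactants: 13 carane aldehyde
Product: 15 tricyclic 2α-alcohol (8,11-cycloeremophil-9-en-2α-ol), via chloro(methyl)aluminium alkoxide 14 (not isolated)
Conditions: Me2AlCl (1.5 equiv), CH2Cl2, −78 → 0 °C; H2O, then aq. KNaC4H4O6
Reagents that add atoms: dimethylaluminium chloride, C[Al](C)Cl (aluminium, methyl and chlorine of 14 only)
Why: Me2AlCl binds the aldehyde oxygen and the activated C2=O reacts with the ene unit H–C9–C10=C1 through a six-centre transition state in which C1 bonds to C2 while the α hydrogen on C9 passes to oxygen, the resulting alkoxyaluminium losing methane so that no protic acid is set free. The closest known reaction type is the Me2AlCl-promoted type 2 intramolecular carbonyl-ene cyclisation of aldehydes tethered to the central carbon of a 1,1-disubstituted alkene, which gives 3-alkylidenecyclohexanols. Ring A (C10, C1, C2, C3, C4, C5) closes in a 6-endo sense with respect to the C10=C1 bond, through a chair fused to ring B in which C14 is axial and C6 and the C4 methyl are equatorial. The one new stereocentre, C2, is set by that chair, because hydrogen transfer is only possible when the carbonyl oxygen is axial on the α face beside the α hydrogen of C9, which gives the 2α (axial) alcohol. The step needs regiocontrol of the hydrogen transfer and this C2 configuration: the first is secured because C5 is quaternary, so C9 carries the only allylic hydrogens and the alkene must end at C9–C10, and the second by the fused chair just described. The cyclopropane is not conjugated with any developing charge and should survive.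

**Step 9**
Reactants: 15 tricyclic 2α-alcohol
Product: 16 2α-acetate
Conditions: Ac2O, pyridine, DMAP (cat.), CH2Cl2, rt
Reagents that add atoms: acetic anhydride, CC(=O)OC(C)=O
Why: DMAP-catalysed acylation of the axial secondary alcohol installs the C2 acetate of the target before any other hydroxyl exists.

**Step 10**
Reactants: 16 2α-acetate
Product: 18 9α-carbinol with 10α-H (2α-acetoxy-8,11-cycloeremophilan-9α-ol), via C9 alkylborane 17 (not isolated)
Conditions: BH3·THF (1.2 equiv), THF, 0 °C; then aq. NaOAc, 30% H2O2, 0 °C → rt
Reagents that add atoms: borane–tetrahydrofuran, [BH3-][O+]1CCCC1 (boron of 17); hydrogen peroxide, OO (oxygen of 18)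
Why: Brown hydroboration–oxidation places boron on the less substituted C9 and hydrogen on C10 by syn addition to the α face, opposite C14 on the adjacent carbon and the cyclopropane bridge (as 2-carene is hydroborated), which sets the trans ring fusion (10α-H), while limited borane at 0 °C and buffered peroxide should spare the acetate.

**Step 11**
Reactants: 18 9α-carbinol
Product: 19 homoallylic tertiary alcohol (2α-acetoxy-10αH-eremophil-8-en-11-ol, 7β side chain)
Conditions: HClO4 (cat.), THF–H2O (3:1), rt
Reagents that add atoms: water, O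
Why: Cyclopropylcarbinyl-to-homoallyl rearrangement, in which ionisation of the 9α C–O bond is assisted by the anti-disposed C8–C11 bond, the strain-free tertiary C11 cation is captured by water and the C8=C9 alkene appears, with C7 untouched and therefore keeping its β substituent.

**Step 12**
Reactants: 19 homoallylic tertiary alcohol
Product: 20 8α,9α,11-triol
Conditions: OsO4 (2 mol%), NMO, acetone–H2O (5:1), rt
Reagents that add atoms: osmium tetroxide, O=[Os](=O)(=O)=O; N-methylmorpholine N-oxide, C[N+]1([O-])CCOCC1; water, O
Why: Upjohn dihydroxylation adds both oxygens syn to the only alkene from the α face, since the β face is covered by axial C14 and by the bulky β substituent on allylic C7.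

**Step 13**
Reactants: 20 8α,9α,11-triol
Product: 21 8α,9α-acetonide with free C11–OH
Conditions: Me2C(OMe)2, PPTS (cat.), CH2Cl2, rt
Reagents that add atoms: 2,2-dimethoxypropane, COC(C)(C)OC
Why: Acid-catalysed transketalisation gives the 1,3-dioxolane of the cis-1,2-diol, the tertiary alcohol being trans to O8 and too hindered to compete.

**Step 14**
Reactants: 21 8α,9α-acetonide
Product: 22 isopropenyl acetonide
Conditions: SOCl2, pyridine, CH2Cl2, −20 → 0 °C
Reagents that add atoms: none
Why: Dehydration through the chlorosulfite with pyridine-mediated E2 loss of an unhindered methyl hydrogen should favour the isopropenyl group, because the alternative C7=C11 alkene would be tetrasubstituted and strained against C6 and the C8 oxygen.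

**Step 15**
Reactants: 22 isopropenyl acetonide
Product: 23 8α,9α-diol (2α-acetoxy-10αH-eremophil-11-ene-8α,9α-diol)
Conditions: AcOH–H2O (4:1), 40 °C
Reagents that add atoms: none
Why: Mild acidic acetonide hydrolysis is tolerated by the acetate and the isopropenyl group, and no cyclic ether can form because C11 is trans to both ring oxygens.

**Step 16**
Reactants: 23 8α,9α-diol; 24 angelic acid
Product: 26 target 2α-acetoxy-9α-angeloyloxy-10αH-eremophil-11-en-8α-ol, via angelic 2,4,6-trichlorobenzoic anhydride 25 (not isolated)
Conditions: 24 (1.3 equiv), 2,4,6-Cl3C6H2COCl, Et3N, toluene, rt; then 23, toluene, 75 °C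
Reagents that add atoms: 2,4,6-trichlorobenzoyl chloride, O=C(Cl)c1c(Cl)cc(Cl)cc1Cl (in 25 only)
Why: Yamaguchi-type mixed-anhydride esterification run without a nucleophilic catalyst should transfer the angeloyl group without Z-to-E isomerisation, and the equatorial C9–OH, remote from the isopropenyl-bearing C7, should acylate in preference to the axial C8–OH.

**Compound list**
1 | (+)-3-carene, (1S,6R)-3,7,7-trimethylbicyclo[4.1.0]hept-3-ene | CC1(C)[C@H]2CC(C)=CC[C@@H]12 | starting material
2 | bis(4-isocaranyl)borane (boron trans to the cyclopropane bridge) | CC1(C)[C@H]2C[C@@H](C)[C@H](B[C@H]3[C@H](C)C[C@@H]4C(C)(C)[C@@H]4C3)C[C@@H]12 | intermediate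
3 | (−)-4-isocaranol, (1S,3R,4R,6R)-3,7,7-trimethylbicyclo[4.1.0]heptan-4-ol | CC1(C)[C@H]2C[C@@H](C)[C@H](O)C[C@@H]12 | intermediate
4 | isocaran-4-one, (1S,3R,6R)-3,7,7-trimethylbicyclo[4.1.0]heptan-4-one | CC1(C)[C@H]2C[C@@H](C)C(=O)C[C@@H]12 | intermediate
5 | isocaran-4-one dimethyl ketal | CC1(C)[C@H]2C[C@@H](C)C(OC)(OC)C[C@@H]12 | intermediate
6 | (E)-crotyl alcohol, (E)-but-2-en-1-ol | C/C=C/CO | starting material
7 | mixed methyl (E)-crotyl ketal of 4 (ketal carbon unassigned) | CC1(C)[C@H]2C[C@@H](C)C(OC)(OC/C=C/C)C[C@@H]12 | intermediate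
8 | (E)-crotyl enol ether, (1S,6R)-4-[(E)-but-2-enyloxy]-3,7,7-trimethylbicyclo[4.1.0]hept-3-ene | CC1(C)[C@H]2CC(C)=C(OC/C=C/C)C[C@@H]12 | intermediate
9 | Claisen ketone, (1S,3R,6R)-3-[(2S)-but-3-en-2-yl]-3,7,7-trimethylbicyclo[4.1.0]heptan-4-one | CC1(C)[C@H]2C[C@](C)([C@@H](C)C=C)C(=O)C[C@@H]12 | intermediate
10 | methylidene diene, (1S,3R,6R)-3-[(2S)-but-3-en-2-yl]-3,7,7-trimethyl-4-methylidenebicyclo[4.1.0]heptane | CC1(C)[C@H]2C[C@](C)([C@@H](C)C=C)C(=C)C[C@@H]12 | intermediate
11 | alkylbis(siamyl)borane from 10 (boron on C2) | CC1(C)[C@H]2C[C@](C)([C@@H](C)CCB(C(C)C(C)C)C(C)C(C)C)C(=C)C[C@@H]12 | intermediate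
12 | primary alcohol, (3S)-3-[(1S,3R,6R)-3,7,7-trimethyl-4-methylidenebicyclo[4.1.0]heptan-3-yl]butan-1-ol | CC1(C)[C@H]2C[C@](C)([C@@H](C)CCO)C(=C)C[C@@H]12 | intermediate
13 | carane aldehyde, (3S)-3-[(1S,3R,6R)-3,7,7-trimethyl-4-methylidenebicyclo[4.1.0]heptan-3-yl]butanal | CC1(C)[C@H]2C[C@](C)([C@@H](C)CC=O)C(=C)C[C@@H]12 | intermediate
14 | chloro(methyl)aluminium alkoxide of 15 | CC1(C)[C@H]2C[C@]3(C)[C@@H](C)C[C@H](O[Al](C)Cl)CC3=C[C@@H]12 | intermediate
15 | tricyclic alcohol, 8,11-cycloeremophil-9-en-2α-ol (4β,5β-dimethyl, β-fused cyclopropane, axial OH) | CC1(C)[C@H]2C[C@]3(C)[C@@H](C)C[C@H](O)CC3=C[C@@H]12 | intermediate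
16 | 2α-acetoxy-8,11-cycloeremophil-9-ene | CC1(C)[C@H]2C[C@]3(C)[C@@H](C)C[C@H](OC(C)=O)CC3=C[C@@H]12 | intermediate
17 | C9 alkylborane (9α-BH2, 10α-H) | CC1(C)[C@H]2C[C@]3(C)[C@@H](C)C[C@H](OC(C)=O)C[C@H]3[C@H](B)[C@@H]12 | intermediate
18 | 2α-acetoxy-10αH-8,11-cycloeremophilan-9α-ol | CC1(C)[C@H]2C[C@]3(C)[C@@H](C)C[C@H](OC(C)=O)C[C@H]3[C@H](O)[C@@H]12 | intermediate
19 | 2α-acetoxy-10αH-eremophil-8-en-11-ol (7β side chain) | CC(C)(O)[C@H]1C[C@]2(C)[C@@H](C)C[C@H](OC(C)=O)C[C@H]2C=C1 | intermediate
20 | 2α-acetoxy-10αH-eremophilane-8α,9α,11-triol | CC(C)(O)[C@H]1C[C@]2(C)[C@@H](C)C[C@H](OC(C)=O)C[C@H]2[C@H](O)[C@@H]1O | intermediate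
21 | 8α,9α-O-isopropylidene derivative of 20 | CC(C)(O)[C@H]1C[C@]2(C)[C@@H](C)C[C@H](OC(C)=O)C[C@H]2[C@@H]3OC(C)(C)O[C@H]13 | intermediate
22 | 2α-acetoxy-8α,9α-isopropylidenedioxy-10αH-eremophil-11-ene | C=C(C)[C@H]1C[C@]2(C)[C@@H](C)C[C@H](OC(C)=O)C[C@H]2[C@@H]3OC(C)(C)O[C@H]13 | intermediate
23 | 2α-acetoxy-10αH-eremophil-11-ene-8α,9α-diol | C=C(C)[C@H]1C[C@]2(C)[C@@H](C)C[C@H](OC(C)=O)C[C@H]2[C@H](O)[C@@H]1O | intermediate
24 | angelic acid, (Z)-2-methylbut-2-enoic acid | C/C=C(/C)C(=O)O | starting material
25 | angelic 2,4,6-trichlorobenzoic anhydride | C/C=C(/C)C(=O)OC(=O)c1c(Cl)cc(Cl)cc1Cl | intermediate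
26 | CNP0217919.1, 2α-acetoxy-9α-angeloyloxy-10αH-eremophil-11-en-8α-ol | C=C(C)[C@H]1C[C@]2(C)[C@@H](C)C[C@H](OC(C)=O)C[C@H]2[C@H](OC(=O)/C(C)=C\C)[C@@H]1O | target

**Step count**
Total: 16 steps. Longest linear sequence: 16 steps from (+)-3-carene (1); crotyl alcohol (6) and angelic acid (24) enter as purchased reagents.

**Steps most likely to fail**

Step 8 (carbonyl-ene closure of ring A). The aluminium-bound aldehyde may react stepwise through the tertiary C10 cation, leading to chloride capture or migration of a C5 substituent. It may also accept a methyl group from aluminium, or close with the oxygen equatorial so that the wrong C2 configuration results. The fallback closes ring A by an aldol condensation; it sets out from aldehyde 13 and comes back at alcohol 15. MeMgBr (THF, −78 °C) would add to 13 to give the methyl carbinol F1, and (n-Pr4N)RuO4/NMO would oxidise it to the methyl ketone F2. Ozonolysis of the exocyclic methylene (O3, CH2Cl2, −78 °C; Me2S) would give the 1,5-diketone F3. KOH in MeOH would then bring about aldol condensation of the methyl ketone onto the C10 carbonyl to give the conjugated enone F4, in which the Grignard carbon has become C1. Deconjugation (KOt-Bu, t-BuOH; cold aq. AcOH quench, kinetic protonation at C1) would give the β,γ-enone F5. Immediate reduction with LiBH(s-Bu)3 (THF, −78 °C, equatorial hydride delivery) would give the axial 2α-alcohol 15. Any C2-epimeric alcohol from step 8 can enter the same line by oxidation to F5.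

Step 4 (ketal Claisen). Methanol may be lost toward C9 instead of C5, the rearrangement may pass through a boat or on the cyclopropane face, and hot acid may attack the cyclopropane. The fallback makes the C4–C5 bond by a regiospecific imine–enamine Michael addition (aza-ene type); it sets out from ketone 4 and comes back at alcohol 12. Condensation of 4 with benzylamine (toluene, azeotropic removal of water) would give the N-benzyl imine F6. Its more substituted secondary enamine tautomer should add to methyl (E)-crotonate (neat, 60–80 °C, or under 10–12 kbar if sluggish) through a compact chair-like arrangement with the ester over nitrogen, on the face opposite the cyclopropane, to give the adduct imine F7. That arrangement places the crotonate methyl where the crotyl methyl sits in the Claisen chair, so the same C4 and C5 configurations are expected. Hydrolysis (aq. AcOH) would give the keto ester F8, and Wittig methylenation (Ph3PCH3Br, NaN(SiMe3)2, THF) the methylidene ester F9. LiAlH4 (Et2O, 0 °C) would reduce F9 to alcohol 12, which rejoins the route at step 7.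

Step 16 (site-selective angeloylation). Acyl transfer may go to O8 or to both hydroxyls, and the slow, heated acylation may allow Z-to-E isomerisation to the tiglate. The fallback activates one oxygen with tin and acylates cold; it sets out from diol 23 and comes back at target 26. Bu2SnO (toluene, reflux, removal of water) would convert 23 into the dibutylstannylene acetal F10, in which the equatorial, less hindered O9 is the reactive oxygen. Angelic acid 24 would be converted without isomerisation into angeloyl chloride F11 with 1-chloro-N,N,2-trimethylprop-1-en-1-amine (CH2Cl2, 0 °C). Reaction of F10 with F11 (CH2Cl2, 0 °C, no amine base) followed by aqueous work-up should give 26.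

**Further compounds**
F1 | step 8 | methyl carbinol from 13 (carbinol carbon unassigned) | CC1(C)[C@H]2C[C@](C)([C@@H](C)CC(C)O)C(=C)C[C@@H]12
F2 | step 8 | methyl ketone with C10 methylene | CC1(C)[C@H]2C[C@](C)([C@@H](C)CC(C)=O)C(=C)C[C@@H]12
F3 | step 8 | 1,5-diketone (C10 ketone, C2 methyl ketone) | CC1(C)[C@H]2C[C@](C)([C@@H](C)CC(C)=O)C(=O)C[C@@H]12
F4 | step 8 | conjugated enone, 8,11-cycloeremophil-1(10)-en-2-one | CC1(C)[C@H]2C[C@]3(C)[C@@H](C)CC(=O)C=C3C[C@@H]12
F5 | step 8 | β,γ-enone, 8,11-cycloeremophil-9-en-2-one | CC1(C)[C@H]2C[C@]3(C)[C@@H](C)CC(=O)CC3=C[C@@H]12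
F6 | step 4 | N-benzyl imine of 4 | CC1(C)[C@H]2C[C@@H](C)C(=NCc3ccccc3)C[C@@H]12
F7 | step 4 | Michael adduct imine | CC1(C)[C@H]2C[C@](C)([C@@H](C)CC(=O)OC)C(=NCc3ccccc3)C[C@@H]12
F8 | step 4 | keto ester, methyl (3S)-3-[(1S,3R,6R)-3,7,7-trimethyl-4-oxobicyclo[4.1.0]heptan-3-yl]butanoate | CC1(C)[C@H]2C[C@](C)([C@@H](C)CC(=O)OC)C(=O)C[C@@H]12
F9 | step 4 | methylidene ester | CC1(C)[C@H]2C[C@](C)([C@@H](C)CC(=O)OC)C(=C)C[C@@H]12
F10 | step 16 | 8α,9α-O-dibutylstannylene acetal of 23 | C=C(C)[C@H]1C[C@]2(C)[C@@H](C)C[C@H](OC(C)=O)C[C@H]2[C@@H]3O[Sn](CCCC)(CCCC)O[C@H]13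
F11 | step 16 | angeloyl chloride | C/C=C(/C)C(=O)Cl
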